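The pitfall in the alpha flask, charged as beta and asked at 15 min, was to run beta's late first-order slope straight on.

common to all: Cat 0.100 M
- beta: Sub 1.00 M; Rgt 2.50 M
- gamma: Sub 0.600 M; Rgt 2.10 M
- eta: Sub 3.00 M; Rgt 2.50 M
- delta: Sub 1.00 M; Rgt 2.50 M; Prd 0.500 M
- alpha: Sub 1.00 M; Rgt 2.50 M; time 15 min

| run | time / min | [Sub] / M |
|---|---|---|
| beta run | 0.29 | 0.938 |
| beta run | 0.46 | 0.898 |
| beta run | 0.73 | 0.844 |
| beta run | 1.2 | 0.753 |
| beta run | 1.8 | 0.654 |
| beta run | 2.9 | 0.509 |
| beta run | 4.6 | 0.358 |
| beta run | 7.3 | 0.220 |
| gamma run | 0.29 | 0.552 |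
| gamma run | 0.46 | 0.536 |
| gamma run | 0.73 | 0.501 |
| gamma run | 1.2 | 0.437 |
| gamma run | 1.8 | 0.380 |
| gamma run | 2.9 | 0.295 |
| gamma run | 4.6 | 0.196 |
| gamma run | 7.3 | 0.119 |
| eta run | 0.29 | 2.868 |
| eta run | 0.46 | 2.806 |
| eta run | 0.73 | 2.694 |
| eta run | 1.2 | 2.517 |
| eta run | 1.8 | 2.297 |
| eta run | 2.9 | 1.948 |
| eta run | 4.6 | 1.491 |
| eta run | 7.3 | 0.987 |
| delta run | 0.29 | 0.935 |
| delta run | 0.46 | 0.898 |
| delta run | 0.73 | 0.838 |
| delta run | 1.2 | 0.747 |
| delta run | 1.8 | 0.653 |
| delta run | 2.9 | 0.507 |
| delta run | 4.6 | 0.357 |
| delta run | 7.3 | 0.218 |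

(scatter of a reading: 0.003 M)

- Overall: Sub + Rgt -> Prd, with Cat as catalyst.
- Constant volume, constant temperature.
- Readings of a species count what is bound in complexes too.
- "The second partner" is Rgt.
- An order is taken over about fifteen percent of the charge, up and down.

* reaction order in [Rgt] at the outset, round the charge of the beta run, defined at two percent of the Sub turned into Prd
* reaction order in [Sub] at the outset, round the charge of the beta run, defined at two percent of the Sub turned into Prd (one fixed amount of Prd, the same in the runs compared)
* the gamma run starts with 0.400 M less of Sub and of Rgt than the beta run, and with no Prd. Compared where both hold the same amount of Sub, once fifteen percent of what the gamma run was charged with has turned into Prd, is the gamma run faster, slower or alike (within a tenth)?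
* Sub in the alpha run at 15 min, as a share of the Sub charged

I read the pseudo-first-order constant, the slope of ln[Sub] against time, from beta: 0.233 min⁻¹ up to 2.9 min, then a lower 0.191 min⁻¹ up to 7.3 min. Thinning Sub should have raised this constant, not lowered it, because eta, charged with 3.00 M, gave less over the first span, 0.149 min⁻¹. Prd showed no hand in it either: delta, charged with 0.500 M of it, read 0.218 M at 7.3 min against 0.220 M in beta, a gap inside the scatter.

So I let the constant fade with time, and I did not separate any part Rgt might play. I took the shape given by a rate first order in Sub and in a Cat lost in pairs: the reciprocal of the constant grows in a straight line with time. That rate integrates in closed form, and two times carry it. The first is T, the time for Sub to fall by a factor e at the outset, which the two reciprocals, placed at the middles of their spans, put at 3.92 min. The second is τ, the time in which the constant falls to half, which they put at 15.0 min. Their ratio is the tail exponent n = τ/T, read as 3.84, and the share of Sub left is (1 + t/τ)^(−n). For alpha at 15 min I reckoned 7.02%, whereas the straight slope gives 5.07%.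

The forecast was 8%, above mine, with orders 0.3 in Rgt and 0.7 in Sub, and gamma faster, holding that “With no product effect, the older catalyst in beta must be dying”.

The flask gave 7.53% in alpha, 0.51 percentage points above my reckoning, with orders 0.075 in Rgt and 0.58 in Sub, and gamma faster.

    Cat + Sub → Cat.Sub (3.762 M⁻¹ min⁻¹)
    Cat.Sub + Rgt → J (38.76 M⁻¹ min⁻¹)
    J → Prd + Cat (9.960 min⁻¹)
    2 Rgt ⇌ Rgt2, settled at all times (2.950 M⁻¹)
    2 Cat → 2 X (1.038 M⁻¹ min⁻¹)

At equal Sub, gamma ran at 1.2 times the rate of beta. Delta started with 0.500 M of Prd, and with n at 3.84 the same law puts the Prd made at half of the Sub charged at 2.98 min, where the delta run gives 3.09 min.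

The runs were computed on assumed constants, and the scatter is random.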